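Assumption: the only stereocentre (C3) decodes from the SMILES as (R). Isoflavan numbering is used (O1, C2–C8a for rings A and C, primed numbers for ring B). Common reagents are not numbered.

## Retrosynthetic overview
1. The hydroxyquinone comes from a 4'-acetoxy-2',5'-dimethoxy ring B by oxidative demethylation, and both prenyl groups come from C-allyl groups by a late double cross-metathesis.
2. Ring C is the only ring built. It is closed at O1–C2 by an intramolecular Mitsunobu etherification of a (2R)-2,3-diarylpropan-1-ol. Rings A and B are bought as arenes, and ring B becomes the quinone last.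
3. The C3–C4 bond comes from an Evans boron aldol between the ring B arylacetyl oxazolidinone and the ring A benzaldehyde. This sets C3, and the C4 carbinol is then removed by ionic hydrogenation.
4. The ring A aldehyde comes from 2,4,6-trihydroxybenzaldehyde. O-allylation and Claisen rearrangement of the chelated OH place the C-allyl group between the later 5-OMe and 7-O.
5. The ring B acid comes from 2,5-dimethoxyphenylacetic acid by formylation, Baeyer–Villiger oxidation, O-allylation and Claisen rearrangement.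

## Fragment A (ring A aldehyde)

Step 1
Reactants: 1 2,4,6-trihydroxybenzaldehyde
Product: 2 2-hydroxy-4,6-bis(methoxymethoxy)benzaldehyde
Conditions: MOMCl (2.2 equiv), iPr2NEt (2.5 equiv), CH2Cl2, 0 °C to rt
Reagents that add atoms: chloromethyl methyl ether COCCl
Why: In this O-alkylation (acetal protection) the para OH and one of the two equivalent ortho OH groups react, while the last OH is held back by its hydrogen bond to the aldehyde.

Step 2
Reactants: 2 2-hydroxy-4,6-bis(methoxymethoxy)benzaldehyde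
Product: 3 2-(allyloxy)-4,6-bis(methoxymethoxy)benzaldehyde
Conditions: allyl bromide, K2CO3, DMF, 50 °C
Reagents that add atoms: allyl bromide C=CCBr
Why: This Williamson ether synthesis acts on the only free phenol, and the MOM ethers and the aldehyde are inert to carbonate.

Step 3
Reactants: 3 2-(allyloxy)-4,6-bis(methoxymethoxy)benzaldehyde
Product: 4 3-allyl-2-hydroxy-4,6-bis(methoxymethoxy)benzaldehyde
Conditions: PhNEt2, 200 °C, sealed tube, argon
Reagents that add atoms: none
Why: In this aromatic Claisen rearrangement the only free ortho position of the allyl ether is C3, so the regiochemistry is unambiguous, and the basic solvent keeps the MOM groups intact.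

Step 4
Reactants: 4 3-allyl-2-hydroxy-4,6-bis(methoxymethoxy)benzaldehyde
Product: 5 3-allyl-2-methoxy-4,6-bis(methoxymethoxy)benzaldehyde
Conditions: MeI, K2CO3, DMF, 40 °C
Reagents that add atoms: iodomethane CI
Why: Williamson O-methylation of the single free phenol installs the later 5-OMe next to the C-allyl group.

Step 5
Reactants: 5 3-allyl-2-methoxy-4,6-bis(methoxymethoxy)benzaldehyde
Product: 6 3-allyl-4,6-dihydroxy-2-methoxybenzaldehyde
Conditions: conc. HCl (cat.), MeOH, 50 °C
Reagents that add atoms: none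
Why: Acid-catalysed transacetalisation removes both MOM groups, and a monosubstituted allyl group does not cyclise onto the phenol under this mild acid.

Step 6
Reactants: 6 3-allyl-4,6-dihydroxy-2-methoxybenzaldehyde
Product: 7 3-allyl-4-(allyloxy)-6-hydroxy-2-methoxybenzaldehyde
Conditions: allyl bromide (1.05 equiv), K2CO3 (1.1 equiv), acetone, reflux
Reagents that add atoms: allyl bromide C=CCBr
Why: This Williamson alkylation is selective because the para OH is more acidic and not chelated, so it reacts well before the ortho OH that is hydrogen-bonded to the aldehyde.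

Step 7
Reactants: 7 3-allyl-4-(allyloxy)-6-hydroxy-2-methoxybenzaldehyde
Product: 8 4-allyl-5-(allyloxy)-2-formyl-3-methoxyphenyl 4-methylbenzenesulfonate
Conditions: TsCl, Et3N, DMAP (cat.), CH2Cl2, 0 °C to rt
Reagents that add atoms: 4-toluenesulfonyl chloride Cc1ccc(cc1)S(=O)(=O)Cl
Why: O-sulfonylation masks the later O1 with an acid-stable and hydride-stable group that also makes the aldehyde more electrophilic for the aldol step.

## Fragment B (ring B imide)

Step 8
Reactants: 9 2-(2,5-dimethoxyphenyl)acetic acid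
Product: 10 methyl 2-(2,5-dimethoxyphenyl)acetate
Conditions: MeOH, H2SO4 (cat.), reflux
Reagents that add atoms: methanol CO
Why: Fischer esterification protects the acid for the Lewis-acid and base steps that follow.

Step 9
Reactants: 10 methyl 2-(2,5-dimethoxyphenyl)acetate
Product: 12 methyl 2-(4-formyl-2,5-dimethoxyphenyl)acetate, via α-chloro ether 11 (not isolated)
Conditions: Cl2CHOMe, TiCl4, CH2Cl2, −10 to 0 °C; then ice/1 M HCl
Reagents that add atoms: dichloromethyl methyl ether COC(Cl)Cl; water O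
Why: Rieche formylation attacks C4 (ortho to OMe, para to the alkyl chain, least hindered), the same selectivity as in 2,5-dimethoxytoluene.

Step 10
Reactants: 12 methyl 2-(4-formyl-2,5-dimethoxyphenyl)acetate
Product: 14 methyl 2-(4-hydroxy-2,5-dimethoxyphenyl)acetate, via aryl formate 13 (not isolated)
Conditions: mCPBA, CH2Cl2, 0 °C to rt, NaHCO3 wash; crude in MeOH, K2CO3 (cat.), 0 °C
Reagents that add atoms: 3-chloroperbenzoic acid OOC(=O)c1cccc(Cl)c1
Why: In this Baeyer–Villiger (Dakin-type) oxidation the electron-rich aryl group migrates, and the labile formate is methanolysed without changing the methyl ester.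

Step 11
Reactants: 14 methyl 2-(4-hydroxy-2,5-dimethoxyphenyl)acetate
Product: 15 methyl 2-[4-(allyloxy)-2,5-dimethoxyphenyl]acetate
Conditions: allyl bromide, K2CO3, acetone, reflux
Reagents that add atoms: allyl bromide C=CCBr
Why: Williamson ether synthesis works here because carbonate deprotonates the phenol but not the arylacetate CH2.

Step 12
Reactants: 15 methyl 2-[4-(allyloxy)-2,5-dimethoxyphenyl]acetate
Product: 16 methyl 2-(3-allyl-4-hydroxy-2,5-dimethoxyphenyl)acetate
Conditions: PhNEt2, 200 °C, sealed tube, argon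
Reagents that add atoms: none
Why: In this aromatic Claisen rearrangement C5 (OMe) and the para carbon C1 are blocked, so the allyl group can only end at C3, the later C3'.

Step 13
Reactants: 16 methyl 2-(3-allyl-4-hydroxy-2,5-dimethoxyphenyl)acetate
Product: 17 methyl 2-[3-allyl-4-(allyloxy)-2,5-dimethoxyphenyl]acetate
Conditions: allyl bromide, K2CO3, DMF, 60 °C
Reagents that add atoms: allyl bromide C=CCBr
Why: Williamson ether synthesis gives an O-allyl group that is stable to acid, base and hydride and is later removed under neutral palladium catalysis.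

Step 14
Reactants: 17 methyl 2-[3-allyl-4-(allyloxy)-2,5-dimethoxyphenyl]acetate
Product: 18 2-[3-allyl-4-(allyloxy)-2,5-dimethoxyphenyl]acetic acid
Conditions: LiOH, THF/MeOH/H2O, rt; then 1 M HCl
Reagents that add atoms: lithium hydroxide [Li+].[OH-]
Why: In this ester saponification all other groups are ethers or alkenes and are inert.

Step 15
Reactants: 18 2-[3-allyl-4-(allyloxy)-2,5-dimethoxyphenyl]acetic acid; 19 (S)-4-benzyloxazolidin-2-one
Product: 21 (S)-3-{2-[3-allyl-4-(allyloxy)-2,5-dimethoxyphenyl]acetyl}-4-benzyloxazolidin-2-one, via mixed pivalic anhydride 20 (not isolated)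
Conditions: PivCl, Et3N, THF, −20 °C; then LiCl, 19, −20 °C to rt
Reagents that add atoms: pivaloyl chloride CC(C)(C)C(=O)Cl (its atoms stay in 20 only)
Why: N-acylation runs through the mixed anhydride, which is attacked at the unhindered arylacetyl carbonyl, and LiCl activates the oxazolidinone so no strong base is needed.

## Union and endgame

Step 16
Reactants: 21 (S)-3-{2-[3-allyl-4-(allyloxy)-2,5-dimethoxyphenyl]acetyl}-4-benzyloxazolidin-2-one; 8 4-allyl-5-(allyloxy)-2-formyl-3-methoxyphenyl 4-methylbenzenesulfonate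
Product: 24 (4S)-4-benzyl-3-{(2S,3S)-2-[3-allyl-4-(allyloxy)-2,5-dimethoxyphenyl]-3-[3-allyl-4-(allyloxy)-2-methoxy-6-(tosyloxy)phenyl]-3-hydroxypropanoyl}oxazolidin-2-one, via boron enolate 22 (not isolated), via boron aldolate 23 (not isolated)
Conditions: Bu2BOTf (1.2 equiv), iPr2NEt (1.4 equiv), CH2Cl2, −78 to 0 °C; 8, −78 to 0 °C; then pH 7 buffer, MeOH, 30% H2O2, 0 °C
Reagents that add atoms: dibutylboron triflate CCCCB(CCCC)OS(=O)(=O)C(F)(F)F (its atoms stay in 22 and 23 only)
Why: In this Evans syn aldol the (Z)-boron enolate reacts through a Zimmerman–Traxler chair on the face away from the benzyl group of the (S)-auxiliary, which sets the α-carbon (later C3) as (2S), while the carbinol centre is erased in step 17.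

Step 17
Reactants: 24 the (2S,3S) syn aldol
Product: 25 (4S)-4-benzyl-3-{(2R)-2-[3-allyl-4-(allyloxy)-2,5-dimethoxyphenyl]-3-[3-allyl-4-(allyloxy)-2-methoxy-6-(tosyloxy)phenyl]propanoyl}oxazolidin-2-one
Conditions: Et3SiH (6 equiv), CF3CO2H (15 equiv), CH2Cl2, 0 °C to rt
Reagents that add atoms: none
Why: In this ionic hydrogenation the carbinol, activated by the para allyloxy and ortho methoxy groups, ionises and is trapped by silane hydride, while monosubstituted alkenes, allyl ethers, tosylate and imide are inert and the α-carbon keeps its geometry (the descriptor changes to R only by priority).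

Step 18
Reactants: 25 the (2R) imide
Product: 26 4-allyl-5-(allyloxy)-2-{(2R)-2-[3-allyl-4-(allyloxy)-2,5-dimethoxyphenyl]-3-hydroxypropyl}-3-methoxyphenyl 4-methylbenzenesulfonate
Conditions: LiBH4 (2 equiv), MeOH (2 equiv), THF, 0 °C; aq. work-up
Reagents that add atoms: none
Why: In this reductive removal of the Evans auxiliary the exocyclic imide carbonyl is reduced quickly to the primary alcohol without epimerisation, the protic additive prevents hydroboration of the alkenes, and 19 is recovered.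

Step 19
Reactants: 26 the (2R) alcohol tosylate
Product: 27 (2R)-2-[3-allyl-4-(allyloxy)-2,5-dimethoxyphenyl]-3-[3-allyl-4-(allyloxy)-6-hydroxy-2-methoxyphenyl]propan-1-ol
Conditions: KOH (10 equiv), dioxane/H2O (3:1), 90 °C; then 1 M HCl
Reagents that add atoms: none
Why: Hydrolysis of the aryl sulfonate (hydroxide attacks sulfur) frees only the phenol next to the side chain, and the stereocentre no longer carries an acidic hydrogen.

Step 20
Reactants: 27 the (2R) phenol alcohol
Product: 28 (3R)-6-allyl-7-(allyloxy)-3-[3-allyl-4-(allyloxy)-2,5-dimethoxyphenyl]-5-methoxychroman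
Conditions: PPh3, DIAD, THF (0.01 M), 0 °C to rt
Reagents that add atoms: none
Why: In this intramolecular Mitsunobu etherification the activated primary carbon is displaced 6-exo-tet by the single free phenol, which closes ring C at C2 and leaves C3 untouched.

Step 21
Reactants: 28 the (3R) bis(allyl ether) chroman
Product: 29 (3R)-6-allyl-3-(3-allyl-4-hydroxy-2,5-dimethoxyphenyl)-5-methoxychroman-7-ol
Conditions: Pd(PPh3)4 (5 mol %), morpholine (10 equiv), THF, rt, argon
Reagents that add atoms: none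
Why: In this Tsuji–Trost deallylation zerovalent palladium ionises only the aryl allyl ethers and morpholine takes up the allyl groups, so the C-allyl groups stay.

Step 22
Reactants: 29 the (3R) diphenol
Product: 30 (3R)-7-acetoxy-3-(4-acetoxy-3-allyl-2,5-dimethoxyphenyl)-6-allyl-5-methoxychroman
Conditions: Ac2O, pyridine, DMAP (cat.), CH2Cl2, rt
Reagents that add atoms: acetic anhydride CC(=O)OC(C)=O
Why: O-acetylation gives groups that are inert to metathesis and that lower the electron density of ring A before the oxidation.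

Step 23
Reactants: 30 the (3R) bis-allyl diacetate
Product: 31 (3R)-7-acetoxy-3-[4-acetoxy-2,5-dimethoxy-3-(3-methylbut-2-enyl)phenyl]-5-methoxy-6-(3-methylbut-2-enyl)chroman
Conditions: 2-methyl-2-butene (large excess), second-generation Grubbs catalyst RuCl2(=CHPh)(PCy3)(H2IMes) (5 mol %), CH2Cl2, 40 °C, sealed tube
Reagents that add atoms: 2-methyl-2-butene CC=C(C)C
Why: In this double olefin cross-metathesis both terminal allyl groups exchange CH2 for CMe2, loss of propene drives the reaction, and the trisubstituted products do not react further.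

Step 24
Reactants: 31 the (3R) bis-prenyl diacetate
Product: 32 (3R)-7-acetoxy-3-[4-acetoxy-3-(3-methylbut-2-enyl)-2,5-dioxocyclohexa-3,6-dienyl]-5-methoxy-6-(3-methylbut-2-enyl)chroman
Conditions: (NH4)2Ce(NO3)6 (2.2 equiv), MeCN/H2O (4:1), −5 to 0 °C, 15 min
Reagents that add atoms: water O
Why: In this oxidative demethylation by tetravalent cerium only ring B has a para-dimethoxy pair that can collapse to a quinone, ring A is meta-oxygenated and acetate-deactivated, and prenyl groups tolerate the short cold exposure.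

Step 25
Reactants: 32 the (3R) acetoxyquinone acetate
Product: 33 target, (3R)-3-[4-hydroxy-3-(3-methylbut-2-enyl)-2,5-dioxocyclohexa-3,6-dienyl]-5-methoxy-6-(3-methylbut-2-enyl)chroman-7-ol
Conditions: K2CO3 (3 equiv), degassed MeOH, 0 °C, argon; then 1 M HCl to pH 3
Reagents that add atoms: none
Why: In this Zemplén-type methanolysis of both acetates the vinylogous anhydride on the quinone cleaves at once, and the resulting hydroxyquinone anion resists nucleophiles and deprotonation at C3, so (3R) is kept.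

## Compound list
1 | 2,4,6-trihydroxybenzaldehyde | O=Cc1c(O)cc(O)cc1O | starting material
2 | 2-hydroxy-4,6-bis(methoxymethoxy)benzaldehyde | O=Cc1c(O)cc(OCOC)cc1OCOC | intermediate
3 | 2-(allyloxy)-4,6-bis(methoxymethoxy)benzaldehyde | O=Cc1c(OCC=C)cc(OCOC)cc1OCOC | intermediate
4 | 3-allyl-2-hydroxy-4,6-bis(methoxymethoxy)benzaldehyde | O=Cc1c(O)c(CC=C)c(OCOC)cc1OCOC | intermediate
5 | 3-allyl-2-methoxy-4,6-bis(methoxymethoxy)benzaldehyde | O=Cc1c(OC)c(CC=C)c(OCOC)cc1OCOC | intermediate
6 | 3-allyl-4,6-dihydroxy-2-methoxybenzaldehyde | O=Cc1c(OC)c(CC=C)c(O)cc1O | intermediate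
7 | 3-allyl-4-(allyloxy)-6-hydroxy-2-methoxybenzaldehyde | O=Cc1c(OC)c(CC=C)c(OCC=C)cc1O | intermediate
8 | 4-allyl-5-(allyloxy)-2-formyl-3-methoxyphenyl 4-methylbenzenesulfonate | O=Cc1c(OC)c(CC=C)c(OCC=C)cc1OS(=O)(=O)c2ccc(C)cc2 | intermediate
9 | 2-(2,5-dimethoxyphenyl)acetic acid | OC(=O)Cc1cc(OC)ccc1OC | starting material
10 | methyl 2-(2,5-dimethoxyphenyl)acetate | COC(=O)Cc1cc(OC)ccc1OC | intermediate
11 | methyl 2-{4-[chloro(methoxy)methyl]-2,5-dimethoxyphenyl}acetate (racemic, not isolated) | COC(=O)Cc1cc(OC)c(C(Cl)OC)cc1OC | intermediate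
12 | methyl 2-(4-formyl-2,5-dimethoxyphenyl)acetate | COC(=O)Cc1cc(OC)c(C=O)cc1OC | intermediate
13 | methyl 2-[4-(formyloxy)-2,5-dimethoxyphenyl]acetate (not isolated) | COC(=O)Cc1cc(OC)c(OC=O)cc1OC | intermediate
14 | methyl 2-(4-hydroxy-2,5-dimethoxyphenyl)acetate | COC(=O)Cc1cc(OC)c(O)cc1OC | intermediate
15 | methyl 2-[4-(allyloxy)-2,5-dimethoxyphenyl]acetate | COC(=O)Cc1cc(OC)c(OCC=C)cc1OC | intermediate
16 | methyl 2-(3-allyl-4-hydroxy-2,5-dimethoxyphenyl)acetate | COC(=O)Cc1cc(OC)c(O)c(CC=C)c1OC | intermediate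
17 | methyl 2-[3-allyl-4-(allyloxy)-2,5-dimethoxyphenyl]acetate | COC(=O)Cc1cc(OC)c(OCC=C)c(CC=C)c1OC | intermediate
18 | 2-[3-allyl-4-(allyloxy)-2,5-dimethoxyphenyl]acetic acid | OC(=O)Cc1cc(OC)c(OCC=C)c(CC=C)c1OC | intermediate
19 | (S)-4-benzyloxazolidin-2-one | O=C1N[C@@H](Cc2ccccc2)CO1 | starting material
20 | 2-[3-allyl-4-(allyloxy)-2,5-dimethoxyphenyl]acetic pivalic anhydride (not isolated) | CC(C)(C)C(=O)OC(=O)Cc1cc(OC)c(OCC=C)c(CC=C)c1OC | intermediate
21 | (S)-3-{2-[3-allyl-4-(allyloxy)-2,5-dimethoxyphenyl]acetyl}-4-benzyloxazolidin-2-one | O=C(Cc1cc(OC)c(OCC=C)c(CC=C)c1OC)N1[C@@H](Cc2ccccc2)COC1=O | intermediate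
22 | (Z)-dibutylboron enolate of 21 (not isolated) | CCCCB(CCCC)O/C(=C\c1cc(OC)c(OCC=C)c(CC=C)c1OC)N1[C@@H](Cc2ccccc2)COC1=O | intermediate
23 | O-dibutylboryl derivative of aldol 24 (not isolated) | O=C(N1[C@@H](Cc2ccccc2)COC1=O)[C@@H](c3cc(OC)c(OCC=C)c(CC=C)c3OC)[C@H](OB(CCCC)CCCC)c4c(OC)c(CC=C)c(OCC=C)cc4OS(=O)(=O)c5ccc(C)cc5 | intermediate
24 | (4S)-auxiliary (2S,3S) syn aldol | O=C(N1[C@@H](Cc2ccccc2)COC1=O)[C@@H](c3cc(OC)c(OCC=C)c(CC=C)c3OC)[C@H](O)c4c(OC)c(CC=C)c(OCC=C)cc4OS(=O)(=O)c5ccc(C)cc5 | intermediate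
25 | (4S)-auxiliary (2R)-2,3-diarylpropanoyl imide | O=C(N1[C@@H](Cc2ccccc2)COC1=O)[C@@H](c3cc(OC)c(OCC=C)c(CC=C)c3OC)Cc4c(OC)c(CC=C)c(OCC=C)cc4OS(=O)(=O)c5ccc(C)cc5 | intermediate
26 | (2R)-2,3-diarylpropan-1-ol, ring A phenol as tosylate | OC[C@@H](c1cc(OC)c(OCC=C)c(CC=C)c1OC)Cc2c(OC)c(CC=C)c(OCC=C)cc2OS(=O)(=O)c3ccc(C)cc3 | intermediate
27 | (2R)-2,3-diarylpropan-1-ol, ring A phenol free | OC[C@@H](c1cc(OC)c(OCC=C)c(CC=C)c1OC)Cc2c(OC)c(CC=C)c(OCC=C)cc2O | intermediate
28 | (3R)-6-allyl-7-(allyloxy)-3-[3-allyl-4-(allyloxy)-2,5-dimethoxyphenyl]-5-methoxychroman | COc1c(CC=C)c(OCC=C)cc2c1C[C@H](c3cc(OC)c(OCC=C)c(CC=C)c3OC)CO2 | intermediate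
29 | (3R)-6-allyl-3-(3-allyl-4-hydroxy-2,5-dimethoxyphenyl)-5-methoxychroman-7-ol | COc1c(CC=C)c(O)cc2c1C[C@H](c3cc(OC)c(O)c(CC=C)c3OC)CO2 | intermediate
30 | (3R)-7-acetoxy-3-(4-acetoxy-3-allyl-2,5-dimethoxyphenyl)-6-allyl-5-methoxychroman | COc1c(CC=C)c(OC(C)=O)cc2c1C[C@H](c3cc(OC)c(OC(C)=O)c(CC=C)c3OC)CO2 | intermediate
31 | (3R)-7-acetoxy-3-(4-acetoxy-2,5-dimethoxy-3-prenylphenyl)-5-methoxy-6-prenylchroman | COc1c(CC=C(C)C)c(OC(C)=O)cc2c1C[C@H](c3cc(OC)c(OC(C)=O)c(CC=C(C)C)c3OC)CO2 | intermediate
32 | (3R)-7-acetoxy-3-(4-acetoxy-3-prenyl-2,5-dioxocyclohexa-3,6-dienyl)-5-methoxy-6-prenylchroman | COc1c(CC=C(C)C)c(OC(C)=O)cc2c1C[C@H](C3=CC(=O)C(OC(C)=O)=C(CC=C(C)C)C3=O)CO2 | intermediate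
33 | CNP0148998.1, (3R)-3-(4-hydroxy-3-prenyl-2,5-dioxocyclohexa-3,6-dienyl)-5-methoxy-6-prenylchroman-7-ol | COc1c(CC=C(C)C)c(O)cc2c1C[C@H](C1=CC(=O)C(O)=C(CC=C(C)C)C1=O)CO2 | target

## Step count
Total steps: 25. The longest linear sequence is 18 steps (9 to 33, steps 8–25). The ring A branch (1 to 8) adds 7 steps and joins at step 16.

## Steps most likely to fail and their fallbacks

**Step 16.** The aldehyde 8 carries two ortho substituents, so the boron enolate may add slowly or the adduct may revert. The fallback sets out from 18 and comes back at 26.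
- Acid 18 is coupled (EDC·HCl, DMAP, CH2Cl2) with commercial (S)-4-benzylthiazolidine-2-thione to the N-acyl thiazolidinethione F1.
- Soft enolisation with TiCl4, iPr2NEt and N-methylpyrrolidinone (CH2Cl2, −78 to 0 °C) and addition of 8 gives the thiazolidinethione syn aldol F2. It has the same (2S,3S) sense. The chlorotitanium enolate activates the hindered aldehyde more strongly than boron does.
- NaBH4 (THF/EtOH, 0 °C) removes the thione auxiliary at once and gives the (1S,2R)-1,3-diol F3, so no retro-aldol-prone imide is carried on.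
- Et3SiH/CF3CO2H (CH2Cl2, 0 °C) removes only the benzylic hydroxyl and delivers 26.

**Step 17.** The cationic deoxygenation could lose a proton to the conjugated diarylacrylimide, which would erase C3, or it could alkylate an electron-rich ring. The fallback sets out from 24 and comes back at 25.
- It replaces the cation by a radical (Barton–McCombie deoxygenation).
- PhOC(S)Cl, pyridine and DMAP (CH2Cl2, 0 °C to rt) give the O-phenyl thionocarbonate F4.
- Bu3SnH with AIBN (toluene, 80 °C) reduces F4 through the benzylic radical, which has no β-leaving group and no alkene within reach, and gives 25.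

**Step 24.** The cerium oxidation could touch the prenyl groups or ring A, or hydrolyse the acetoxyquinone. The fallback sets out from 30 and comes back at 33.
- The oxidation is moved ahead of the metathesis, and the final oxidation is left to air.
- (NH4)2Ce(NO3)6 (MeCN/H2O, 0 °C) acts on 30, which holds only robust terminal alkenes, and gives the bis-allyl acetoxyquinone F5.
- Reductive acetylation (Zn, Ac2O, pyridine) stores F5 as the bis-allyl tetraacetate F6.
- Cross-metathesis with 2-methyl-2-butene, as in step 23, gives the bis-prenyl tetraacetate F7.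
- K2CO3 in degassed MeOH liberates the tetraphenol F8.
- Only the 2',4',5'-trihydroxy ring of F8 autoxidises when the basic solution is opened to air, and acidification gives 33.

## Further compounds
F1 | step 16 | (S)-3-{2-[3-allyl-4-(allyloxy)-2,5-dimethoxyphenyl]acetyl}-4-benzylthiazolidine-2-thione | O=C(Cc1cc(OC)c(OCC=C)c(CC=C)c1OC)N1[C@@H](Cc2ccccc2)CSC1=S
F2 | step 16 | (4S)-thiazolidinethione (2S,3S) syn aldol | O=C(N1[C@@H](Cc2ccccc2)CSC1=S)[C@@H](c3cc(OC)c(OCC=C)c(CC=C)c3OC)[C@H](O)c4c(OC)c(CC=C)c(OCC=C)cc4OS(=O)(=O)c5ccc(C)cc5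
F3 | step 16 | (1S,2R)-2-[3-allyl-4-(allyloxy)-2,5-dimethoxyphenyl]-1-[3-allyl-4-(allyloxy)-2-methoxy-6-(tosyloxy)phenyl]propane-1,3-diol | OC[C@@H](c1cc(OC)c(OCC=C)c(CC=C)c1OC)[C@H](O)c2c(OC)c(CC=C)c(OCC=C)cc2OS(=O)(=O)c3ccc(C)cc3
F4 | step 17 | O-phenyl thionocarbonate of aldol 24 | O=C(N1[C@@H](Cc2ccccc2)COC1=O)[C@@H](c3cc(OC)c(OCC=C)c(CC=C)c3OC)[C@H](OC(=S)Oc6ccccc6)c4c(OC)c(CC=C)c(OCC=C)cc4OS(=O)(=O)c5ccc(C)cc5
F5 | step 24 | (3R)-7-acetoxy-3-(4-acetoxy-3-allyl-2,5-dioxocyclohexa-3,6-dienyl)-6-allyl-5-methoxychroman | COc1c(CC=C)c(OC(C)=O)cc2c1C[C@H](C3=CC(=O)C(OC(C)=O)=C(CC=C)C3=O)CO2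
F6 | step 24 | (3R)-7-acetoxy-6-allyl-3-(2,4,5-triacetoxy-3-allylphenyl)-5-methoxychroman | COc1c(CC=C)c(OC(C)=O)cc2c1C[C@H](c3cc(OC(C)=O)c(OC(C)=O)c(CC=C)c3OC(C)=O)CO2
F7 | step 24 | (3R)-7-acetoxy-5-methoxy-6-prenyl-3-(2,4,5-triacetoxy-3-prenylphenyl)chroman | COc1c(CC=C(C)C)c(OC(C)=O)cc2c1C[C@H](c3cc(OC(C)=O)c(OC(C)=O)c(CC=C(C)C)c3OC(C)=O)CO2
F8 | step 24 | (3R)-5-methoxy-6-prenyl-3-(2,4,5-trihydroxy-3-prenylphenyl)chroman-7-ol | COc1c(CC=C(C)C)c(O)cc2c1C[C@H](c3cc(O)c(O)c(CC=C(C)C)c3O)CO2
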